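**Plan**
- The target is a linear triaryl ether: ring A (2,4,6-trihydroxyphenyl) – O – ring B (3,5-dihydroxy-1,4-phenylene) – O – ring C (3,4,5-trihydroxyphenyl). All eight hydroxyls are released last from methyl ethers (two are already free after the key step).
- Ring C is cut at C2–C3 and C5–C6. Its C3–C4–C5 segment with three oxygens is a methoxymalonyl unit; C2–C1–C6, with the ether oxygen on C1, is the isopropenyl ether of the ring A–B phenol, so the B–O–C bond exists before ring C does.
- The isopropenyl ether goes back through the acetate to the ring B phenol, the phenol to an aldehyde (Baeyer–Villiger), and the A–O–B bond to an SNAr between a ring A phenol and a ring B fluoroaldehyde.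
- Forward: rings A and B are joined, formyl is exchanged for oxygen, the oxygen becomes an enol ether, ring C is grown on it by a [3+3] double acylation, and BBr3 frees the phenols.
- The target has no stereocentre, so no stereocontrol is needed.

Key step: step 7

Remark: 1, 2 and 8 are taken as purchasable; the C–H centre between the two carbonyl groups of 11 and 12 is configurationally labile and is written without configuration.

**Step 1**
Reactants: 1 2,4,6-trimethoxyphenol; 2 4-fluoro-2,6-dimethoxybenzaldehyde
Product: 3 2,6-dimethoxy-4-(2,4,6-trimethoxyphenoxy)benzaldehyde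
Conditions: K2CO3, DMF, 110 °C
Reagents that add atoms: none
Why: Nucleophilic aromatic substitution (SNAr); the fluoride para to the formyl group should be displaced by the phenoxide of 1 through a Meisenheimer adduct stabilised by the aldehyde, as is usual for 4-fluorobenzaldehydes and phenols.

**Step 2**
Reactants: 3 2,6-dimethoxy-4-(2,4,6-trimethoxyphenoxy)benzaldehyde
Product: 5 2,6-dimethoxy-4-(2,4,6-trimethoxyphenoxy)phenol, via aryl formate 4 (not isolated)
Conditions: mCPBA, CH2Cl2, 0 °C to rt; then K2CO3 (cat.), MeOH, rt
Reagents that add atoms: mCPBA, OOC(=O)c1cccc(Cl)c1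
Why: Baeyer–Villiger (Dakin-type) oxidation; the aryl group flanked by two methoxy groups and para to an aryloxy group should migrate in preference to hydrogen, and the formate is then cleaved by transesterification with methanol.

**Step 3**
Reactants: 5 2,6-dimethoxy-4-(2,4,6-trimethoxyphenoxy)phenol
Product: 6 2,6-dimethoxy-4-(2,4,6-trimethoxyphenoxy)phenyl acetate
Conditions: Ac2O, DMAP (cat.), pyridine, rt
Reagents that add atoms: acetic anhydride, CC(=O)OC(C)=O
Why: DMAP-catalysed O-acetylation, which is reliable even for phenols flanked by two ortho substituents.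

**Step 4**
Reactants: 6 2,6-dimethoxy-4-(2,4,6-trimethoxyphenoxy)phenyl acetate
Product: 7 2-[2,6-dimethoxy-4-(2,4,6-trimethoxyphenoxy)phenoxy]propene
Conditions: Cp2TiMe2, toluene, 70 °C, dark; filtration through basic Al2O3
Reagents that add atoms: dimethyltitanocene Cp2TiMe2, C[Ti+2]C.c1cc[cH-]c1.c1cc[cH-]c1
Why: Petasis methylenation; Cp2Ti=CH2 formed on heating should add to the ester carbonyl by [2+2] cycloaddition and release the enol ether by cycloreversion, and the aryl methyl ethers and the diaryl ether are inert to it.

**Step 5**
Reactants: 8 dimethyl methoxymalonate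
Product: 9 methoxymalonic acid
Conditions: KOH, MeOH/H2O, rt; then HCl (aq), 0 °C
Reagents that add atoms: potassium hydroxide, [K+].[OH-]
Why: Saponification of both esters by acyl–oxygen cleavage; acidifying in the cold should avoid decarboxylation of the malonic acid.

**Step 6**
Reactants: 9 methoxymalonic acid
Product: 10 methoxymalonyl dichloride
Conditions: (COCl)2, DMF (cat.), CH2Cl2, 0 °C to rt; short-path distillation
Reagents that add atoms: oxalyl chloride, O=C(Cl)C(=O)Cl
Why: Acid chloride formation through the catalytic chloroiminium (Vilsmeier-type) species at room temperature, well below the temperature at which malonic acids decarboxylate.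

**Step 7**
Reactants: 7 2-[2,6-dimethoxy-4-(2,4,6-trimethoxyphenoxy)phenoxy]propene; 10 methoxymalonyl dichloride
Product: 13 5-[2,6-dimethoxy-4-(2,4,6-trimethoxyphenoxy)phenoxy]-2-methoxybenzene-1,3-diol, via enol ether keto acid chloride 11 (not isolated), via cyclohexenedione tautomer 12 (not isolated)
Conditions: 2,6-di-tert-butyl-4-methylpyridine, CH2Cl2, high dilution, 7 added slowly to 10, −40 °C to rt; then NaHCO3 (aq)
Reagents that add atoms: none
Why: Proposed new method: the terminal carbon of the enol ether in 7 attacks one acyl chloride of 10, and the aryloxy-stabilised oxocarbenium ion sheds a proton from its methyl group to give the transposed enol ether 11, which sets ring C bond C2–C3. The new terminal carbon of 11 then attacks the second acyl chloride in a 6-(enolendo)-exo-trig closure that sets bond C5–C6, and the vinylogous ester dione 12 enolises twice to the resorcinol 13, the gain of aromaticity making the sequence irreversible. The closest known reaction type is the Effenberger cyclisation, in which methyl enol ethers of cyclohexanones are C-acylated twice by malonyl dichloride to cyclic 1,3-diones, together with the pyranone synthesis from malonyl dichlorides and ketones or silyl enol ethers; neither has been shown on an aryl isopropenyl ether or with a benzene ring as the outcome. No stereocentre is created, since the labile C4–H centre of 11 and 12 ends as an aromatic carbon. The step needs carbon rather than oxygen acylation in the closure and enol ether rather than arene acylation: the aryl group on the enol oxygen cannot be expelled, which shuts off closure to a 4-hydroxy-2-pyranone, and the absence of a Lewis acid, the low temperature and the hindered pyridine base (which binds HCl without opening the enol ether) should keep the electron-rich rings A and B from Friedel–Crafts acylation.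

**Step 8**
Reactants: 13 5-[2,6-dimethoxy-4-(2,4,6-trimethoxyphenoxy)phenoxy]-2-methoxybenzene-1,3-diol
Product: 14 5-[2,6-dihydroxy-4-(2,4,6-trihydroxyphenoxy)phenoxy]benzene-1,2,3-triol
Conditions: BBr3 (excess), CH2Cl2, −78 °C to rt, argon; then degassed H2O, 0 °C
Reagents that add atoms: none
Why: Lewis acid-mediated cleavage of all six aryl methyl ethers (bromide attacks the methyl carbon of the boron-complexed ether); the diaryl ether bonds offer no sp3 carbon for attack and should persist.

**Compound list**
1 | 2,4,6-trimethoxyphenol | COc1cc(OC)c(O)c(OC)c1 | starting material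
2 | 4-fluoro-2,6-dimethoxybenzaldehyde | COc1cc(F)cc(OC)c1C=O | starting material
3 | 2,6-dimethoxy-4-(2,4,6-trimethoxyphenoxy)benzaldehyde | COc1cc(Oc2c(OC)cc(OC)cc2OC)cc(OC)c1C=O | intermediate
4 | 2,6-dimethoxy-4-(2,4,6-trimethoxyphenoxy)phenyl formate | COc1cc(Oc2c(OC)cc(OC)cc2OC)cc(OC)c1OC=O | intermediate
5 | 2,6-dimethoxy-4-(2,4,6-trimethoxyphenoxy)phenol | COc1cc(Oc2c(OC)cc(OC)cc2OC)cc(OC)c1O | intermediate
6 | 2,6-dimethoxy-4-(2,4,6-trimethoxyphenoxy)phenyl acetate | COc1cc(Oc2c(OC)cc(OC)cc2OC)cc(OC)c1OC(C)=O | intermediate
7 | 2-[2,6-dimethoxy-4-(2,4,6-trimethoxyphenoxy)phenoxy]propene | C=C(C)Oc1c(OC)cc(Oc2c(OC)cc(OC)cc2OC)cc1OC | intermediate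
8 | dimethyl methoxymalonate | COC(C(=O)OC)C(=O)OC | starting material
9 | methoxymalonic acid | COC(C(=O)O)C(=O)O | intermediate
10 | methoxymalonyl dichloride | COC(C(=O)Cl)C(=O)Cl | intermediate
11 | 5-[2,6-dimethoxy-4-(2,4,6-trimethoxyphenoxy)phenoxy]-2-methoxy-3-oxohex-5-enoyl chloride | C=C(CC(=O)C(OC)C(=O)Cl)Oc1c(OC)cc(Oc2c(OC)cc(OC)cc2OC)cc1OC | intermediate
12 | 5-[2,6-dimethoxy-4-(2,4,6-trimethoxyphenoxy)phenoxy]-2-methoxycyclohex-4-ene-1,3-dione | COC1C(=O)CC(Oc2c(OC)cc(Oc3c(OC)cc(OC)cc3OC)cc2OC)=CC1=O | intermediate
13 | 5-[2,6-dimethoxy-4-(2,4,6-trimethoxyphenoxy)phenoxy]-2-methoxybenzene-1,3-diol | COc1c(O)cc(Oc2c(OC)cc(Oc3c(OC)cc(OC)cc3OC)cc2OC)cc1O | intermediate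
14 | 5-[2,6-dihydroxy-4-(2,4,6-trihydroxyphenoxy)phenoxy]benzene-1,2,3-triol | Oc1cc(O)c(Oc2cc(O)c(Oc3cc(O)c(O)c(O)c3)c(O)c2)c(O)c1 | target

**Step count**
Total: 8 steps. Longest linear sequence: 6 steps (1, 2, 3, 4, 7, 8); steps 5 and 6 form a two-step branch that joins at step 7.

**Steps most likely to fail**

Step 7 (proposed method). Several processes may compete with the planned double acylation:
- Friedel–Crafts acylation of ring A;
- intermolecular acylation of a second enol ether, leading to oligomers;
- acid-induced cleavage of the enol ether back to 5;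
- stalling at the acyclic stage 11.

Fallback with known chemistry: set out from 5 and attach ring C ready-made by an Ullmann-type diaryl ether coupling with 5-iodo-1,2,3-trimethoxybenzene (COc1cc(I)cc(OC)c1OC; CuI, picolinic acid, K3PO4, DMSO, 90 °C). These conditions tolerate hindered phenols and electron-rich aryl iodides. The coupling should give 5-[2,6-dimethoxy-4-(2,4,6-trimethoxyphenoxy)phenoxy]-1,2,3-trimethoxybenzene F1. Cleavage of its eight methyl ethers with BBr3 in CH2Cl2 (−78 °C to rt, then water) brings the path back to the route at 14.

Step 4. The methylenation may stop short on the hindered aryl ester, the titanium intermediate may lose the aryloxide, or the acid-labile enol ether may hydrolyse during isolation. Fallback: set out from 5 and form the O–C(sp2) bond directly by a copper-catalysed Ullmann-type vinylation with 2-bromopropene (CuI, N,N-dimethylglycine, Cs2CO3, dioxane, sealed vessel, 80 °C). This returns to the route at 7 without passing through 6; no new compound is formed on this path (F0).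

Step 8. Cleavage may remain incomplete at the methyl ethers flanked by two oxygens, ipso protonation of the electron-rich rings by HBr may break a diaryl ether bond, and the pyrogallol ring may oxidise in air during work-up. Fallback: set out from 13 and exchange methyl for silyl instead of hydrogen, using iodotrimethylsilane Me3SiI in CHCl3 at 50 °C. This should give 1,2,3-tris(trimethylsilyloxy)-5-[2,6-bis(trimethylsilyloxy)-4-(2,4,6-tris(trimethylsilyloxy)phenoxy)phenoxy]benzene F2, in which every oxygen stays capped and protected from oxidation. Neutral methanolysis at rt under argon then releases the phenols and returns to the route at 14.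

**Further compounds**
F1 | step 7 | 5-[2,6-dimethoxy-4-(2,4,6-trimethoxyphenoxy)phenoxy]-1,2,3-trimethoxybenzene | COc1cc(Oc2c(OC)cc(Oc3c(OC)cc(OC)cc3OC)cc2OC)cc(OC)c1OC
F0 | step 4 | none | none
F2 | step 8 | 1,2,3-tris(trimethylsilyloxy)-5-[2,6-bis(trimethylsilyloxy)-4-(2,4,6-tris(trimethylsilyloxy)phenoxy)phenoxy]benzene | C[Si](C)(C)Oc1cc(O[Si](C)(C)C)c(Oc2cc(O[Si](C)(C)C)c(Oc3cc(O[Si](C)(C)C)c(O[Si](C)(C)C)c(O[Si](C)(C)C)c3)c(O[Si](C)(C)C)c2)c(O[Si](C)(C)C)c1
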